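The readings are calculated with constants of no real substance, noise included.

The target in the violet flask climbs to a top and then falls back to a steady level, so I ask how quickly its excess over that level dies away.

- violet: starting material 2 mM; free catalyst 20 µM; the very flask that is asked about, followed so far
- flask: starting material 2.0 mM; free catalyst 20 µM; time 20 min

violet run (percent of the starting material charged)

| time / min | target / % |
|---|---|
| 0.167 | 33 |
| 0.333 | 49 |
| 1.00 | 31 |
| 3.00 | 17 |
| 8.00 | 19 |

(each reading ± 1.5 percentage points)

- time up to 20 min at which target stands highest
- the amount of target, in percent of the starting material charged, at that time

- the numbers in the tables scatter with a standard deviation of 1.5 percentage points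

The height of the top rests on the reading of 49 % at 0.333 min, and any error there passes straight into my answer. The readings at 3.00 min and 8.00 min say nothing about the top, but their mean gives the level, 18.0 %. The fall from 0.333 min to 1.00 min then gives the time in which the height over the level halves. One scatter of 1.5 points added to the reading at 1.00 min makes that time 0.608 min, and the same added to the level makes it 0.491 min, so both count. The reading at 0.167 min does not enter. I take the excess halving time as 0.532 min.

The forecast puts the top at 0.37 min with 49 %, since “the sampled point sits close to the top”.

The violet flask peaks at 0.445 min, later than forecast, with 49.2 %, while 22.9 % of the starting material still stands.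

    starting material + free catalyst ⇌ catalyst intermediate A (K = 730 /M, k = 4560 /M/s)
    catalyst intermediate A ⇌ catalyst intermediate B (K = 1.90, k = 21.8 /s)
    catalyst intermediate B → free catalyst + target (k = 58.2 /s)
    starting material + target → side product (k = 1.74 /M/s)
    target + free catalyst ⇌ isomer of the product + free catalyst, rate k5*[free catalyst]*[target] forward; the back reaction follows from the equilibrium constant (K = 4.20, k = 1750 /M/s)

From that top, my level and halving time give 23.5 % at 1.78 min, and the violet flask holds 21.0 %, lower than that, so my halving time reads long. The isomer step runs in proportion to free catalyst (pseudo-first-order in target). So for the neighbour charged with 0.0050 mM, a quarter of the catalyst, I stretch that long halving time to 2.13 min. Then 20 min holds 9.39 of them, and I expect target near my level. That neighbour ends at 16.6 %, below my level, with 13.9 % side product against 3.97 % in the violet flask.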